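**Retrosynthetic overview**

1. Feature: the benzene ring (C3a, C4, C5, C6, C7, C7a) carries oxygen at C5 and C7, the lactone carbonyl C1 on C7a and the carbinol C3 on C3a. This is a 6-alkyl-2,4-dioxygenated benzoate, and its six ring carbons map onto a 4-carbomethoxycyclohexane-1,3-dione (side chain on C3 numbered C1'–C14').
2. Late disconnections: the acetate at C10' (step 11) and the methyl ether at C7 (step 10). Before these, arene and lactone go back to dione ester 15 (step 9); the iodine–methanol aromatisation installs the C5 methyl ether, unmasks the side chain and closes the lactone ring O2–C1.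
3. Key disconnection: C7a–C3a (Michael) and C6–C7 (Claisen) between dimethyl malonate 13 and the (S)-gamma-silyloxy methyl enone 12 (step 8).
4. Enone 12 comes from aldehyde 7 by D-proline alpha-aminoxylation and Wittig olefination (sets C3); 7 comes from alkene 6 by linear hydroformylation; the C10' carbinol is set by catalytic asymmetric addition of a ketal-bearing dialkylzinc to undec-10-enal.
5. Ring order: the carbocycle is built first in non-aromatic form (step 8), then aromatised with lactone closure in one operation (step 9).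

Key step: step 8

Remark on the chemistry: the ring stereocentres created in step 8 (present in 14, 15 and 16) should form as mixtures and are left unassigned, because aromatisation removes them.

**Step 1**
Reactants: 1 2-(2-bromoethyl)-2-methyl-1,3-dioxolane
Product: 2 2-(2-iodoethyl)-2-methyl-1,3-dioxolane
Conditions: NaI (3 equiv), NaHCO3 (cat.), acetone, reflux
Reagents that add atoms: sodium iodide, [Na+].[I-]
Why: Finkelstein halide exchange (SN2) at the primary carbon is driven by precipitation of NaBr from acetone and leaves the dioxolane untouched, giving the iodide needed for iodine–zinc exchange.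

**Step 2**
Reactants: 2 2-(2-iodoethyl)-2-methyl-1,3-dioxolane; 3 undec-10-enal
Product: 5 (3R)-1-(2-methyl-1,3-dioxolan-2-yl)tridec-12-en-3-ol, via bis[2-(2-methyl-1,3-dioxolan-2-yl)ethyl]zinc 4 (not isolated)
Conditions: 2, Et2Zn, CuI (cat.), neat, 50 °C, then EtI/Et2Zn removed in vacuo; Ti(OiPr)4, (1R,2R)-1,2-bis(trifluoromethanesulfonamido)cyclohexane (8 mol%), toluene, −20 °C, then 3; aq NH4Cl
Reagents that add atoms: none
Why: Iodine–zinc exchange with Et2Zn should give the ketal-bearing dialkylzinc 4, which adds to the aldehyde in a titanium/chiral bis(sulfonamide)-catalysed asymmetric dialkylzinc addition; the (1R,2R) ligand is expected to direct alkyl transfer to the Si face of 3, which by CIP priority (ketal arm above the alkenyl chain) is the (R) carbinol, and the terminal alkene and the ketal do not react.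

**Step 3**
Reactants: 5 (3R)-1-(2-methyl-1,3-dioxolan-2-yl)tridec-12-en-3-ol
Product: 6 tert-butyldimethyl{[(3R)-1-(2-methyl-1,3-dioxolan-2-yl)tridec-12-en-3-yl]oxy}silane
Conditions: TBSCl, imidazole, DMF, rt
Reagents that add atoms: tert-butyldimethylsilyl chloride, CC(C)(C)[Si](C)(C)Cl
Why: Imidazole-promoted O-silylation of the secondary alcohol involves only the O–H bond (retention) and masks the alcohol for the carbonyl chemistry ahead.

**Step 4**
Reactants: 6 tert-butyldimethyl{[(3R)-1-(2-methyl-1,3-dioxolan-2-yl)tridec-12-en-3-yl]oxy}silane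
Product: 7 (12R)-12-[(tert-butyldimethylsilyl)oxy]-14-(2-methyl-1,3-dioxolan-2-yl)tetradecanal
Conditions: Rh(acac)(CO)2 (1 mol%), BIPHEPHOS (3 mol%), CO/H2 (1:1, 5 bar), toluene, 60 °C
Reagents that add atoms: carbon monoxide, [C-]#[O+]
Why: Rhodium-catalysed hydroformylation with the wide-bite-angle bisphosphite BIPHEPHOS should add H and CHO across the terminal alkene with high linear selectivity under neutral conditions that spare the silyl ether and the ketal, giving the one-carbon-longer aldehyde directly.

**Step 5**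
Reactants: 7 (12R)-12-[(tert-butyldimethylsilyl)oxy]-14-(2-methyl-1,3-dioxolan-2-yl)tetradecanal; 8 1-(triphenyl-lambda5-phosphanylidene)propan-2-one
Product: 10 (3E,5S,15R)-5-(anilinooxy)-15-[(tert-butyldimethylsilyl)oxy]-17-(2-methyl-1,3-dioxolan-2-yl)heptadec-3-en-2-one, via alpha-anilinooxy aldehyde 9 (not isolated)
Conditions: D-proline (20 mol%), PhNO, CHCl3, 4 °C; then 8, 0 °C → rt
Reagents that add atoms: nitrosobenzene, O=Nc1ccccc1
Why: Proline-catalysed alpha-aminoxylation (enamine nitroso aldol, oxygen delivered to the enamine face held by the carboxylic acid hydrogen bond) with D-proline should set the (S) carbinol that becomes C3, and immediate Wittig olefination with the stabilised ylide 8 traps the configurationally labile aldehyde 9 as the (E)-enone without added base.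

**Step 6**
Reactants: 10 (3E,5S,15R)-5-(anilinooxy)-15-[(tert-butyldimethylsilyl)oxy]-17-(2-methyl-1,3-dioxolan-2-yl)heptadec-3-en-2-one
Product: 11 (3E,5S,15R)-15-[(tert-butyldimethylsilyl)oxy]-5-hydroxy-17-(2-methyl-1,3-dioxolan-2-yl)heptadec-3-en-2-one
Conditions: Cu(OAc)2·H2O (30 mol%), EtOH, rt
Reagents that add atoms: none
Why: Copper diacetate catalyses the redox-neutral cleavage of the O–N bond of the O-alkyl-N-phenylhydroxylamine (the anilino fragments ending as azobenzene), which should release the allylic alcohol without reducing the enone or touching silyl ether and ketal; the C–O bond at the stereocentre is not broken.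

**Step 7**
Reactants: 11 (3E,5S,15R)-15-[(tert-butyldimethylsilyl)oxy]-5-hydroxy-17-(2-methyl-1,3-dioxolan-2-yl)heptadec-3-en-2-one
Product: 12 (3E,5S,15R)-5,15-bis[(tert-butyldimethylsilyl)oxy]-17-(2-methyl-1,3-dioxolan-2-yl)heptadec-3-en-2-one
Conditions: TBSCl, imidazole, DMAP (cat.), DMF, 0 °C → rt
Reagents that add atoms: tert-butyldimethylsilyl chloride, CC(C)(C)[Si](C)(C)Cl
Why: Imidazole-promoted silylation at oxygen should give the base-stable gamma-silyloxy enone required for the annulation, and the mild amine base does not enolise the enone.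

**Step 8**
Reactants: 12 (3E,5S,15R)-5,15-bis[(tert-butyldimethylsilyl)oxy]-17-(2-methyl-1,3-dioxolan-2-yl)heptadec-3-en-2-one; 13 dimethyl malonate
Product: 15 methyl 6-[(1S,11R)-1,11-bis[(tert-butyldimethylsilyl)oxy]-13-(2-methyl-1,3-dioxolan-2-yl)tridecyl]-2,4-dioxocyclohexane-1-carboxylate, via Michael adduct 14 (not isolated)
Conditions: 13 (1.5 equiv), NaOMe (0.2 equiv), MeOH–THF, 0 °C; then NaOMe (1.5 equiv), 60 °C; AcOH, 0 °C
Reagents that add atoms: none
Why: Methoxide generates the malonate anion, which adds 1,4 to the enone (Michael addition, forming C7a–C3a); the methyl ketone of adduct 14 is then deprotonated at its CH3 group and attacks one malonate ester carbonyl with loss of methoxide (intramolecular Claisen condensation, forming C6–C7). This is the classical malonate Michael–Claisen annulation of alk-3-en-2-ones to 6-substituted methyl 2,4-dioxocyclohexanecarboxylates. The carbocycle closes by 6-exo-trig acyl substitution; the internal CH2 enolate could only give a four-membered ring, so the regiochemistry is fixed by ring size, and deprotonation of the product to its delocalised dione enolate pulls both equilibria forward. The two new ring stereocentres (C3a, C7a) arise under substrate control only and are not assigned, since both are erased on aromatisation. The selectivity that matters is conjugate addition ahead of gamma-deprotonation of 12, which would scramble C3: it is secured by running the addition at 0 °C with catalytic methoxide and an excess of the far more acidic malonate, so that the enone is consumed before stoichiometric base and heat are applied, after which the C3–H is no longer acidic. The silyl ethers and the dioxolane are expected to tolerate methoxide, and the mild acetic acid quench keeps them in place.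

**Step 9**
Reactants: 15 methyl 6-[(1S,11R)-1,11-bis[(tert-butyldimethylsilyl)oxy]-13-(2-methyl-1,3-dioxolan-2-yl)tridecyl]-2,4-dioxocyclohexane-1-carboxylate
Product: 17 (3S)-7-hydroxy-3-[(10R)-10-hydroxy-13-oxotetradecyl]-5-methoxy-2-benzofuran-1(3H)-one, via deprotected lactone-dione 16 (not isolated)
Conditions: I2 (1.2 equiv), MeOH, reflux; then 1 M aq HCl, THF, rt
Reagents that add atoms: methanol, CO; water, O
Why: Iodine–methanol oxidative aromatisation of the cyclohexane-1,3-dione (methyl enol ether at the carbonyl remote from the acyl group, alpha-iodination, loss of HI) should give the 5-methoxy-7-hydroxy arene, while the HI released in hot methanol cleaves both silyl ethers and the ketal so that the C3 hydroxyl lactonises onto the ester by acyl substitution (C3–O bond intact, hence retention); the aqueous acid stage hydrolyses any methyl ketal of the side-chain ketone.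

**Step 10**
Reactants: 17 (3S)-7-hydroxy-3-[(10R)-10-hydroxy-13-oxotetradecyl]-5-methoxy-2-benzofuran-1(3H)-one
Product: 18 (3S)-3-[(10R)-10-hydroxy-13-oxotetradecyl]-5,7-dimethoxy-2-benzofuran-1(3H)-one
Conditions: MeI, K2CO3, DMF, rt
Reagents that add atoms: iodomethane, CI
Why: Williamson O-methylation of the only acidic OH (the lactone-chelated 7-phenol) uses carbonate, a base too weak to alkylate the secondary alcohol or to epimerise C3.

**Step 11**
Reactants: 18 (3S)-3-[(10R)-10-hydroxy-13-oxotetradecyl]-5,7-dimethoxy-2-benzofuran-1(3H)-one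
Product: 19 (3S)-3-[(10R)-10-acetoxy-13-oxotetradecyl]-5,7-dimethoxy-2-benzofuran-1(3H)-one
Conditions: Ac2O, pyridine, DMAP (cat.), CH2Cl2, rt
Reagents that add atoms: acetic anhydride, CC(=O)OC(C)=O
Why: DMAP-catalysed acylation of the one remaining hydroxyl (O–H only, retention) should complete the target, the ketone, lactone and aryl ethers being inert.

**Compound list**

1 | 2-(2-bromoethyl)-2-methyl-1,3-dioxolane | CC1(CCBr)OCCO1 | starting material
2 | 2-(2-iodoethyl)-2-methyl-1,3-dioxolane | CC1(CCI)OCCO1 | intermediate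
3 | undec-10-enal | C=CCCCCCCCCC=O | starting material
4 | bis[2-(2-methyl-1,3-dioxolan-2-yl)ethyl]zinc | CC1(CC[Zn]CCC2(C)OCCO2)OCCO1 | intermediate (not isolated)
5 | (3R)-1-(2-methyl-1,3-dioxolan-2-yl)tridec-12-en-3-ol | C=CCCCCCCCC[C@H](CCC1(C)OCCO1)O | intermediate
6 | tert-butyldimethyl{[(3R)-1-(2-methyl-1,3-dioxolan-2-yl)tridec-12-en-3-yl]oxy}silane | C=CCCCCCCCC[C@H](CCC1(C)OCCO1)O[Si](C)(C)C(C)(C)C | intermediate
7 | (12R)-12-[(tert-butyldimethylsilyl)oxy]-14-(2-methyl-1,3-dioxolan-2-yl)tetradecanal | O=CCCCCCCCCCC[C@H](CCC1(C)OCCO1)O[Si](C)(C)C(C)(C)C | intermediate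
8 | 1-(triphenyl-lambda5-phosphanylidene)propan-2-one | CC(=O)C=P(c1ccccc1)(c1ccccc1)c1ccccc1 | starting material
9 | (2S,12R)-2-(anilinooxy)-12-[(tert-butyldimethylsilyl)oxy]-14-(2-methyl-1,3-dioxolan-2-yl)tetradecanal | O=C[C@@H](ONc1ccccc1)CCCCCCCCC[C@H](CCC1(C)OCCO1)O[Si](C)(C)C(C)(C)C | intermediate (not isolated)
10 | (3E,5S,15R)-5-(anilinooxy)-15-[(tert-butyldimethylsilyl)oxy]-17-(2-methyl-1,3-dioxolan-2-yl)heptadec-3-en-2-one | CC(=O)/C=C/[C@H](CCCCCCCCC[C@H](CCC1(C)OCCO1)O[Si](C)(C)C(C)(C)C)ONc1ccccc1 | intermediate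
11 | (3E,5S,15R)-15-[(tert-butyldimethylsilyl)oxy]-5-hydroxy-17-(2-methyl-1,3-dioxolan-2-yl)heptadec-3-en-2-one | CC(=O)/C=C/[C@H](CCCCCCCCC[C@H](CCC1(C)OCCO1)O[Si](C)(C)C(C)(C)C)O | intermediate
12 | (3E,5S,15R)-5,15-bis[(tert-butyldimethylsilyl)oxy]-17-(2-methyl-1,3-dioxolan-2-yl)heptadec-3-en-2-one | CC(=O)/C=C/[C@H](CCCCCCCCC[C@H](CCC1(C)OCCO1)O[Si](C)(C)C(C)(C)C)O[Si](C)(C)C(C)(C)C | intermediate
13 | dimethyl malonate | COC(=O)CC(=O)OC | starting material
14 | dimethyl 2-[(5S,15R)-5,15-bis[(tert-butyldimethylsilyl)oxy]-17-(2-methyl-1,3-dioxolan-2-yl)-2-oxoheptadecan-4-yl]propanedioate (C4 unassigned) | COC(=O)C(C(=O)OC)C(CC(C)=O)[C@H](CCCCCCCCC[C@H](CCC1(C)OCCO1)O[Si](C)(C)C(C)(C)C)O[Si](C)(C)C(C)(C)C | intermediate (not isolated)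
15 | methyl 6-[(1S,11R)-1,11-bis[(tert-butyldimethylsilyl)oxy]-13-(2-methyl-1,3-dioxolan-2-yl)tridecyl]-2,4-dioxocyclohexane-1-carboxylate (ring stereocentres unassigned) | COC(=O)C1C(=O)CC(=O)CC1[C@H](CCCCCCCCC[C@H](CCC2(C)OCCO2)O[Si](C)(C)C(C)(C)C)O[Si](C)(C)C(C)(C)C | intermediate
16 | (3S)-3-[(10R)-10-hydroxy-13-oxotetradecyl]-3a,4-dihydro-2-benzofuran-1,5,7(3H,6H,7aH)-trione (C3a, C7a unassigned) | O=C1CC(=O)C2C(C1)[C@H](CCCCCCCCC[C@H](CCC(C)=O)O)OC2=O | intermediate (not isolated)
17 | (3S)-7-hydroxy-3-[(10R)-10-hydroxy-13-oxotetradecyl]-5-methoxy-2-benzofuran-1(3H)-one | COc1cc(O)c2c(c1)[C@H](CCCCCCCCC[C@H](CCC(C)=O)O)OC2=O | intermediate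
18 | (3S)-3-[(10R)-10-hydroxy-13-oxotetradecyl]-5,7-dimethoxy-2-benzofuran-1(3H)-one | COc1cc(OC)c2c(c1)[C@H](CCCCCCCCC[C@H](CCC(C)=O)O)OC2=O | intermediate
19 | (3S)-3-[(10R)-10-acetoxy-13-oxotetradecyl]-5,7-dimethoxy-2-benzofuran-1(3H)-one | COc1cc(OC)c2c(c1)[C@H](CCCCCCCCC[C@H](CCC(C)=O)OC(C)=O)OC2=O | target

**Step count**

Total steps: 11. Longest linear sequence: 11 steps (1 to 19; 3 enters at step 2, 8 at step 5, 13 at step 8).

**Steps most likely to fail**

1. Step 8. Gamma-deprotonation of the enone could outrun a sterically slowed intermolecular conjugate addition, eroding C3 or isomerising the enone; methoxide could also remove a silyl group on prolonged heating.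
Fallback (from 11, back at 17): the conjugate addition is made intramolecular through an ester tether. Acylation of 11 with methyl 3-chloro-3-oxopropanoate (pyridine, CH2Cl2, 0 °C) should give the mixed methyl malonate ester F1. Catalytic Cs2CO3 in MeCN at rt should then close the butyrolactone by 5-exo-trig Michael addition, giving the keto lactone F2. KOtBu in THF at 0 °C should effect the Claisen closure of the carbocycle, giving the bicyclic lactone-dione F3. The same two C–C bonds are formed, but the Michael step is fast under carbonate and no longer competes with gamma-deprotonation. Treating F3 under the conditions of step 9 should remove the remaining silyl ether and the ketal and aromatise, rejoining the route at 17.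

2. Step 9. The acid-driven events that accompany the oxidation may run incompletely or unselectively (partial desilylation, persistent methyl ketals, reversible iodination next to the side-chain ketone), giving mixtures instead of one aromatised lactone.
Fallback (from 15, back at 17): the oxidation is separated from the deprotection. O-Methylation of 15 (Me2SO4, K2CO3, acetone, rt) at the unhindered C4 oxygen should give the vinylogous methyl ester F4. Dehydrogenation with DDQ (1,4-dioxane, rt to 50 °C) should give the fully protected methyl 2-hydroxy-4-methoxybenzoate F5. Aqueous HF in MeCN at rt would then remove both silyl ethers and the ketal with lactonisation, giving 17.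

3. Step 5. The alpha-aminoxy aldehyde may racemise or oligomerise before it is olefinated, or the gamma-aminoxy enone may fragment at the N–O bond under the reaction conditions.
Fallback (from 6, back at 12): the C3 carbinol is set by resolution and the enone by metathesis.
- Hydroboration–oxidation of 6 (9-BBN, THF; NaOH, H2O2) should give the primary alcohol F6.
- Dess–Martin periodinane (NaHCO3, CH2Cl2) should give the aldehyde F7.
- Vinylmagnesium bromide (THF, −78 °C) should give the allylic alcohol F8 as a mixture at C3.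
- Sharpless kinetic resolution (Ti(OiPr)4, D-(−)-diisopropyl tartrate, tBuOOH, 4 Å sieves, CH2Cl2, −20 °C) should epoxidise the (3R) epimer and leave the (3S)-allylic alcohol F9.
- Silylation (TBSCl, imidazole, DMF) should give the bis-silyl ether F10.
- Cross-metathesis with but-3-en-2-one and the second-generation Grubbs catalyst (H2IMes)(PCy3)Cl2Ru=CHPh (CH2Cl2, 40 °C) should give 12.

**Further compounds**

F1 | step 8 | methyl (3E,5S,15R)-15-[(tert-butyldimethylsilyl)oxy]-17-(2-methyl-1,3-dioxolan-2-yl)-2-oxoheptadec-3-en-5-yl propanedioate | CC(=O)/C=C/[C@H](CCCCCCCCC[C@H](CCC1(C)OCCO1)O[Si](C)(C)C(C)(C)C)OC(=O)CC(=O)OC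
F2 | step 8 | methyl (5S)-5-[(10R)-10-[(tert-butyldimethylsilyl)oxy]-12-(2-methyl-1,3-dioxolan-2-yl)dodecyl]-2-oxo-4-(2-oxopropyl)oxolane-3-carboxylate (C3, C4 unassigned) | COC(=O)C1C(CC(C)=O)[C@H](CCCCCCCCC[C@H](CCC2(C)OCCO2)O[Si](C)(C)C(C)(C)C)OC1=O
F3 | step 8 | (3S)-3-[(10R)-10-[(tert-butyldimethylsilyl)oxy]-12-(2-methyl-1,3-dioxolan-2-yl)dodecyl]-3a,4-dihydro-2-benzofuran-1,5,7(3H,6H,7aH)-trione (C3a, C7a unassigned) | O=C1CC(=O)C2C(C1)[C@H](CCCCCCCCC[C@H](CCC3(C)OCCO3)O[Si](C)(C)C(C)(C)C)OC2=O
F4 | step 9 | methyl 6-[(1S,11R)-1,11-bis[(tert-butyldimethylsilyl)oxy]-13-(2-methyl-1,3-dioxolan-2-yl)tridecyl]-4-methoxy-2-oxocyclohex-3-ene-1-carboxylate (ring stereocentres unassigned) | COC(=O)C1C(=O)C=C(OC)CC1[C@H](CCCCCCCCC[C@H](CCC2(C)OCCO2)O[Si](C)(C)C(C)(C)C)O[Si](C)(C)C(C)(C)C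
F5 | step 9 | methyl 2-[(1S,11R)-1,11-bis[(tert-butyldimethylsilyl)oxy]-13-(2-methyl-1,3-dioxolan-2-yl)tridecyl]-6-hydroxy-4-methoxybenzoate | COC(=O)c1c(O)cc(OC)cc1[C@H](CCCCCCCCC[C@H](CCC2(C)OCCO2)O[Si](C)(C)C(C)(C)C)O[Si](C)(C)C(C)(C)C
F6 | step 5 | (11R)-11-[(tert-butyldimethylsilyl)oxy]-13-(2-methyl-1,3-dioxolan-2-yl)tridecan-1-ol | OCCCCCCCCCC[C@H](CCC1(C)OCCO1)O[Si](C)(C)C(C)(C)C
F7 | step 5 | (11R)-11-[(tert-butyldimethylsilyl)oxy]-13-(2-methyl-1,3-dioxolan-2-yl)tridecanal | O=CCCCCCCCCC[C@H](CCC1(C)OCCO1)O[Si](C)(C)C(C)(C)C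
F8 | step 5 | (13R)-13-[(tert-butyldimethylsilyl)oxy]-15-(2-methyl-1,3-dioxolan-2-yl)pentadec-1-en-3-ol (C3 unassigned) | C=CC(O)CCCCCCCCC[C@H](CCC1(C)OCCO1)O[Si](C)(C)C(C)(C)C
F9 | step 5 | (3S,13R)-13-[(tert-butyldimethylsilyl)oxy]-15-(2-methyl-1,3-dioxolan-2-yl)pentadec-1-en-3-ol | C=C[C@@H](O)CCCCCCCCC[C@H](CCC1(C)OCCO1)O[Si](C)(C)C(C)(C)C
F10 | step 5 | (3S,13R)-3,13-bis[(tert-butyldimethylsilyl)oxy]-15-(2-methyl-1,3-dioxolan-2-yl)pentadec-1-ene | C=C[C@@H](O[Si](C)(C)C(C)(C)C)CCCCCCCCC[C@H](CCC1(C)OCCO1)O[Si](C)(C)C(C)(C)C
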